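Numbering the core C1 (OMe bridgehead), C2 (CHOH), C3 (CHOMe), C4, C5 (allyl bridgehead), C6 (CHMe), C7 (CHAr), C8 (C=O), the bicycle is opened at C2–C3 and C1–C2 to a cyclopentanone. Everything rests on C5 and C6 being the α- and β-carbons of the C8 ketone in the five-membered ring C1–C8–C5–C6–C7, next to aryl-bearing C7: a (4R)-4-aryl-2-prenylcyclopent-2-enone takes methyl at C6 and allyl at C5 in one cuprate addition–enolate alkylation, relaying the catalytically set C7 centre to C6 and quaternary C5. The prenyl arm is the masked C4–C3 unit; the enone comes regiospecifically from an allyl β-keto ester.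

Key step: step 5

Remarks on the chemistry:
- Assumption: Rh/(S)-BINAP is taken to deliver the aryl group to enone 5 with the facial sense it shows with cyclopent-2-en-1-one ((S)-3-aryl ketone pattern), for both enantiomers of the racemic quaternary centre, which is removed in step 4. If the opposite sense were found, (R)-BINAP would be used.
- Prenyl = 3-methylbut-2-en-1-yl; Ar = 3,4,5-trimethoxyphenyl. Cyclopentanones 12–18 keep the locants of 12 (C1 carbonyl, C2 quaternary, C3 methyl, C4 aryl, C5 α′-carbon).

Step 1
Reactants: 1 allyl 2-oxocyclopentane-1-carboxylate; 2 1-bromo-3-methylbut-2-ene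
Product: 3 allyl 1-prenyl-2-oxocyclopentane-1-carboxylate (racemic)
Conditions: K2CO3, acetone, reflux
Reagents that add atoms: none
Why: C-alkylation of the stabilised β-keto ester enolate (acetoacetic ester-type alkylation) by the primary allylic bromide should give the quaternary carbon, whose configuration is irrelevant because it is removed in step 4.

Step 2
Reactants: 3 allyl 1-prenyl-2-oxocyclopentane-1-carboxylate
Product: 5 allyl 1-prenyl-2-oxocyclopent-3-ene-1-carboxylate (racemic), via lithium enolate 4 (not isolated)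
Conditions: LDA, THF, −78 °C; then PhS(Cl)=N-t-Bu, −78 °C
Reagents that add atoms: none
Why: The ketone has a single enolisable α-carbon, so kinetic deprotonation followed by Mukaiyama dehydrogenation (attack of the enolate on sulfur, then syn-elimination of the sulfenamide) should place the double bond regiospecifically at C3–C4 at low temperature without touching the prenyl or allyl groups.

Step 3
Reactants: 5 allyl 1-prenyl-2-oxocyclopent-3-ene-1-carboxylate; 6 (3,4,5-trimethoxyphenyl)boronic acid
Product: 7 allyl (4S)-1-prenyl-2-oxo-4-(3,4,5-trimethoxyphenyl)cyclopentane-1-carboxylate (both C1 epimers)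
Conditions: [Rh(OH)((S)-BINAP)]2 (3 mol% Rh), 6 (2.5 equiv), dioxane/H2O 10:1, 35 °C
Reagents that add atoms: none
Why: Hayashi–Miyaura rhodium-catalysed asymmetric 1,4-addition: the aryl–rhodium species should add to the unsubstituted β-carbon under catalyst control to set the (4S) aryl centre (the future C7) in both C1 epimers, and the neutral hydroxo-rhodium conditions should leave the allyl β-keto ester intact.

Step 4
Reactants: 7 allyl (4S)-1-prenyl-2-oxo-4-(3,4,5-trimethoxyphenyl)cyclopentane-1-carboxylate
Product: 8 (4R)-2-prenyl-4-(3,4,5-trimethoxyphenyl)cyclopent-2-en-1-one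
Conditions: Pd(OAc)2 (5 mol%), dppe (5 mol%), MeCN, 80 °C
Reagents that add atoms: none
Why: Tsuji palladium-catalysed decarboxylation–dehydrogenation of an allyl β-keto ester: ionisation and loss of CO2 give a π-allylpalladium enolate only at the prenyl-bearing carbon, and β-hydride elimination into the ring in acetonitrile should give the 2-substituted enone under neutral conditions that neither epimerise the γ-aryl centre nor move the double bond toward the arene.

Step 5
Reactants: 8 (4R)-2-prenyl-4-(3,4,5-trimethoxyphenyl)cyclopent-2-en-1-one; 9 lithium dimethylcuprate; 10 allyl bromide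
Product: 12 (2S,3S,4R)-2-allyl-3-methyl-2-prenyl-4-(3,4,5-trimethoxyphenyl)cyclopentan-1-one, via lithium enolate 11 (not isolated)
Conditions: 9 (pre-formed solution), Et2O, −78 → −40 °C; then 10 (excess), HMPA, THF, −78 → −20 °C
Reagents that add atoms: none
Why: The cuprate adds by π-complexation, oxidative addition at the β-carbon and reductive elimination, forming the C6–CH3 bond (core numbering) on the face opposite the adjacent C7 aryl group and giving enolate 11 with its double bond fixed between C8 and C5; SN2 alkylation by allyl bromide then forms the C5–allyl bond. The closest known reaction type is the three-component coupling of cyclopentenones by organocuprate conjugate addition and in situ enolate alkylation, as used for 2,2,3-trisubstituted cyclopentanones and prostanoids. No ring is closed. C6 is controlled by the C7 aryl group (1,2-anti addition), and the quaternary C5 by the new C6 methyl group (allyl enters anti to it, leaving the prenyl arm cis to methyl and trans to aryl). The step needs C-alkylation at C5 without enolate equilibration toward C1, which the regiodefined enolate, the excess of reactive allylic bromide and the polar additive at low temperature should secure. It also needs 1,2-anti facial selectivity, which rests on the adjacent methyl group outweighing the 1,3-related aryl group, as in trans,trans prostanoid couplings.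

Step 6
Reactants: 12 (2S,3S,4R)-2-allyl-3-methyl-2-prenyl-4-(3,4,5-trimethoxyphenyl)cyclopentan-1-one
Product: 14 (2S,3S,4R)-2-allyl-5-hydroxy-3-methyl-2-prenyl-4-(3,4,5-trimethoxyphenyl)cyclopentan-1-one (C5 epimers), via potassium enolate 13 (not isolated)
Conditions: KHMDS, THF, −78 °C; then 2-(phenylsulfonyl)-3-phenyloxaziridine, −78 °C; AcOH
Reagents that add atoms: 2-(phenylsulfonyl)-3-phenyloxaziridine, O=S(=O)(N1OC1c1ccccc1)c1ccccc1
Why: Davis enolate hydroxylation: the ketone can enolise only toward C5, and the potassium enolate should take oxygen from the N-sulfonyloxaziridine mainly anti to the neighbouring aryl group; the configuration of this centre does not matter because it is planarised again in step 8.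

Step 7
Reactants: 14 (2S,3S,4R)-2-allyl-5-hydroxy-3-methyl-2-prenyl-4-(3,4,5-trimethoxyphenyl)cyclopentan-1-one
Product: 15 (2S,3S,4R)-2-allyl-5-methoxy-3-methyl-2-prenyl-4-(3,4,5-trimethoxyphenyl)cyclopentan-1-one (C5 epimers)
Conditions: MeI, Ag2O, MeCN, 40 °C, dark
Reagents that add atoms: iodomethane, CI
Why: Purdie methylation (silver oxide-promoted Williamson-type O-alkylation) of the secondary α-ketol under essentially neutral conditions should avoid enediol isomerisation and C-alkylation.

Step 8
Reactants: 15 (2S,3S,4R)-2-allyl-5-methoxy-3-methyl-2-prenyl-4-(3,4,5-trimethoxyphenyl)cyclopentan-1-one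
Product: 17 (2S,3S,4R,5R)-2-allyl-5-(hydroxymethyl)-5-methoxy-3-methyl-2-prenyl-4-(3,4,5-trimethoxyphenyl)cyclopentan-1-one, via lithium enolate 16 (not isolated)
Conditions: LiHMDS, THF, −78 °C; then CH2O (monomer in THF), −78 °C; AcOH, −78 °C
Reagents that add atoms: formaldehyde, C=O
Why: Aldol hydroxymethylation of the chelated lithium enolate of the α-methoxy ketone: formaldehyde should enter anti to the adjacent aryl group, setting the quaternary C1 with methoxy cis to aryl and the hydroxymethyl carbon (future C2) cis to the prenyl arm, and the cold acidic quench should prevent retro-aldol cleavage.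

Step 9
Reactants: 17 (2S,3S,4R,5R)-2-allyl-5-(hydroxymethyl)-5-methoxy-3-methyl-2-prenyl-4-(3,4,5-trimethoxyphenyl)cyclopentan-1-one
Product: 18 (2S,3S,4R,5R)-2-allyl-2-[(3,3-dimethyloxiran-2-yl)methyl]-5-(hydroxymethyl)-5-methoxy-3-methyl-4-(3,4,5-trimethoxyphenyl)cyclopentan-1-one (both epoxide epimers)
Conditions: mCPBA (1.05 equiv), CH2Cl2, 0 °C
Reagents that add atoms: 3-chloroperoxybenzoic acid, OOC(=O)c1cccc(Cl)c1
Why: Prilezhaev epoxidation strongly favours the electron-rich trisubstituted prenyl alkene over the monosubstituted allyl alkene, and with one equivalent of peracid at 0 °C the ketone should not undergo Baeyer–Villiger oxidation; the new epoxide centre is lost in step 11.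

Step 10
Reactants: 18 (2S,3S,4R,5R)-2-allyl-2-[(3,3-dimethyloxiran-2-yl)methyl]-5-(hydroxymethyl)-5-methoxy-3-methyl-4-(3,4,5-trimethoxyphenyl)cyclopentan-1-one
Product: 19 (1R,3S,4S,5R)-3-allyl-3-[(3,3-dimethyloxiran-2-yl)methyl]-1-methoxy-4-methyl-2-oxo-5-(3,4,5-trimethoxyphenyl)cyclopentane-1-carbaldehyde
Conditions: Dess–Martin periodinane, pyridine, CH2Cl2, 0 °C → rt
Reagents that add atoms: none
Why: Dess–Martin oxidation of the neopentyl primary alcohol under buffered, non-basic conditions should give the non-enolisable β-keto aldehyde without retro-aldol cleavage, deformylation or epoxide opening.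

Step 11
Reactants: 19 (1R,3S,4S,5R)-3-allyl-3-[(3,3-dimethyloxiran-2-yl)methyl]-1-methoxy-4-methyl-2-oxo-5-(3,4,5-trimethoxyphenyl)cyclopentane-1-carbaldehyde
Product: 20 (1R,3S,4S,5R)-3-allyl-1-methoxy-4-methyl-2-oxo-3-(2-oxoethyl)-5-(3,4,5-trimethoxyphenyl)cyclopentane-1-carbaldehyde
Conditions: H5IO6, THF/H2O, 0 °C → rt; used at once
Reagents that add atoms: none
Why: Periodic acid cleavage of the trisubstituted epoxide (acid-catalysed hydration at the tertiary carbon, then Malaprade glycol cleavage) should release the C3 aldehyde and acetone while the allyl group, the ketone and the aryl ethers are inert.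

Step 12
Reactants: 20 (1R,3S,4S,5R)-3-allyl-1-methoxy-4-methyl-2-oxo-3-(2-oxoethyl)-5-(3,4,5-trimethoxyphenyl)cyclopentane-1-carbaldehyde
Product: 21 (1R,2R,3R,5S,6S,7R)-5-allyl-2,3-dihydroxy-1-methoxy-6-methyl-7-(3,4,5-trimethoxyphenyl)bicyclo[3.2.1]octan-8-one
Conditions: SmI2 (2.4 equiv), THF, −78 → −20 °C, no HMPA; then aq. NH4Cl
Reagents that add atoms: none
Why: Samarium(II) iodide-mediated intramolecular pinacol coupling of the 1,6-dialdehyde: the aldehydes are reduced far faster than the hindered ketone, the ketyls couple on a samarium(III) template to form C2–C3 and the six-membered ring as a cis-diol, and this diol should lie on the exo face (C2–OH axial, C3–OH equatorial) because the endo face at C3 is blocked by the C6 methyl group, while leaving out HMPA keeps the ketone and the allyl group out of the reaction.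

Step 13
Reactants: 21 (1R,2R,3R,5S,6S,7R)-5-allyl-2,3-dihydroxy-1-methoxy-6-methyl-7-(3,4,5-trimethoxyphenyl)bicyclo[3.2.1]octan-8-one
Product: 23 (1R,2R,3R,5S,6S,7R)-5-allyl-2-hydroxy-1,3-dimethoxy-6-methyl-7-(3,4,5-trimethoxyphenyl)bicyclo[3.2.1]octan-8-one, via stannylene acetal 22 (not isolated)
Conditions: Bu2SnO, toluene, reflux (−H2O); then MeI, CsF (2 equiv), DMF, rt
Reagents that add atoms: iodomethane, CI
Why: Regioselective alkylation of a cis-diol through its dibutylstannylene acetal: fluoride-activated methylation should occur at the equatorial, less hindered C3 oxygen and not at the axial C2 oxygen beside quaternary C1, and retro-aldol opening of the β-hydroxy ketone is excluded because it would require a bridgehead enolate.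

Compound list
1 | allyl 2-oxocyclopentane-1-carboxylate | C=CCOC(=O)C1CCCC1=O | starting material
2 | 1-bromo-3-methylbut-2-ene (prenyl bromide) | CC(C)=CCBr | starting material
3 | allyl 1-(3-methylbut-2-en-1-yl)-2-oxocyclopentane-1-carboxylate (racemic) | C=CCOC(=O)C1(CC=C(C)C)CCCC1=O | intermediate
4 | lithium 5-(allyloxycarbonyl)-5-(3-methylbut-2-en-1-yl)cyclopent-1-en-1-olate (racemic; not isolated) | [Li+].[O-]C1=CCCC1(CC=C(C)C)C(=O)OCC=C | intermediate
5 | allyl 1-(3-methylbut-2-en-1-yl)-2-oxocyclopent-3-ene-1-carboxylate (racemic) | C=CCOC(=O)C1(CC=C(C)C)CC=CC1=O | intermediate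
6 | (3,4,5-trimethoxyphenyl)boronic acid | OB(O)c1cc(OC)c(OC)c(OC)c1 | starting material
7 | allyl (4S)-1-(3-methylbut-2-en-1-yl)-2-oxo-4-(3,4,5-trimethoxyphenyl)cyclopentane-1-carboxylate (both C1 epimers) | C=CCOC(=O)C1(CC=C(C)C)C[C@H](c2cc(OC)c(OC)c(OC)c2)CC1=O | intermediate
8 | (4R)-2-(3-methylbut-2-en-1-yl)-4-(3,4,5-trimethoxyphenyl)cyclopent-2-en-1-one | O=C1C[C@@H](c2cc(OC)c(OC)c(OC)c2)C=C1CC=C(C)C | intermediate
9 | lithium dimethylcuprate | [Li+].C[Cu-]C | starting material
10 | allyl bromide (3-bromoprop-1-ene) | C=CCBr | starting material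
11 | lithium (3S,4R)-3-methyl-2-(3-methylbut-2-en-1-yl)-4-(3,4,5-trimethoxyphenyl)cyclopent-1-en-1-olate (not isolated) | [Li+].[O-]C1=C(CC=C(C)C)[C@@H](C)[C@H](c2cc(OC)c(OC)c(OC)c2)C1 | intermediate
12 | (2S,3S,4R)-2-allyl-3-methyl-2-(3-methylbut-2-en-1-yl)-4-(3,4,5-trimethoxyphenyl)cyclopentan-1-one (aryl/methyl trans, methyl/allyl trans) | C=CC[C@@]1(CC=C(C)C)C(=O)C[C@@H](c2cc(OC)c(OC)c(OC)c2)[C@@H]1C | intermediate
13 | potassium enolate of 12 (C1=C5 enolate; C2, C3, C4 as in 12; not isolated) | [K+].C=CC[C@@]1(CC=C(C)C)C([O-])=C[C@@H](c2cc(OC)c(OC)c(OC)c2)[C@@H]1C | intermediate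
14 | (2S,3S,4R)-2-allyl-5-hydroxy-3-methyl-2-(3-methylbut-2-en-1-yl)-4-(3,4,5-trimethoxyphenyl)cyclopentan-1-one (C5 epimers) | C=CC[C@@]1(CC=C(C)C)C(=O)C(O)[C@@H](c2cc(OC)c(OC)c(OC)c2)[C@@H]1C | intermediate
15 | (2S,3S,4R)-2-allyl-5-methoxy-3-methyl-2-(3-methylbut-2-en-1-yl)-4-(3,4,5-trimethoxyphenyl)cyclopentan-1-one (C5 epimers) | C=CC[C@@]1(CC=C(C)C)C(=O)C(OC)[C@@H](c2cc(OC)c(OC)c(OC)c2)[C@@H]1C | intermediate
16 | lithium enolate of 15 (C1=C5 enolate; C2, C3, C4 as in 12; not isolated) | [Li+].C=CC[C@@]1(CC=C(C)C)C([O-])=C(OC)[C@@H](c2cc(OC)c(OC)c(OC)c2)[C@@H]1C | intermediate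
17 | (2S,3S,4R,5R)-2-allyl-5-(hydroxymethyl)-5-methoxy-3-methyl-2-(3-methylbut-2-en-1-yl)-4-(3,4,5-trimethoxyphenyl)cyclopentan-1-one (methoxy cis to aryl; hydroxymethyl cis to prenyl) | C=CC[C@@]1(CC=C(C)C)C(=O)[C@](OC)(CO)[C@@H](c2cc(OC)c(OC)c(OC)c2)[C@@H]1C | intermediate
18 | (2S,3S,4R,5R)-2-allyl-2-[(3,3-dimethyloxiran-2-yl)methyl]-5-(hydroxymethyl)-5-methoxy-3-methyl-4-(3,4,5-trimethoxyphenyl)cyclopentan-1-one (both epoxide epimers) | C=CC[C@@]1(CC2OC2(C)C)C(=O)[C@](OC)(CO)[C@@H](c2cc(OC)c(OC)c(OC)c2)[C@@H]1C | intermediate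
19 | (1R,3S,4S,5R)-3-allyl-3-[(3,3-dimethyloxiran-2-yl)methyl]-1-methoxy-4-methyl-2-oxo-5-(3,4,5-trimethoxyphenyl)cyclopentane-1-carbaldehyde (both epoxide epimers) | C=CC[C@@]1(CC2OC2(C)C)C(=O)[C@](OC)(C=O)[C@@H](c2cc(OC)c(OC)c(OC)c2)[C@@H]1C | intermediate
20 | (1R,3S,4S,5R)-3-allyl-1-methoxy-4-methyl-2-oxo-3-(2-oxoethyl)-5-(3,4,5-trimethoxyphenyl)cyclopentane-1-carbaldehyde | C=CC[C@@]1(CC=O)C(=O)[C@](OC)(C=O)[C@@H](c2cc(OC)c(OC)c(OC)c2)[C@@H]1C | intermediate
21 | (1R,2R,3R,5S,6S,7R)-5-allyl-2,3-dihydroxy-1-methoxy-6-methyl-7-(3,4,5-trimethoxyphenyl)bicyclo[3.2.1]octan-8-one (2-OH axial, 3-OH equatorial, both exo; methyl endo; aryl exo) | C=CC[C@@]12C[C@@H](O)[C@@H](O)[C@@](OC)(C1=O)[C@@H](c1cc(OC)c(OC)c(OC)c1)[C@@H]2C | intermediate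
22 | 2,3-O-dibutylstannylene acetal of 21 (not isolated) | C=CC[C@@]12C[C@@H](O[Sn](CCCC)(CCCC)O3)[C@@H]3[C@@](OC)(C1=O)[C@@H](c1cc(OC)c(OC)c(OC)c1)[C@@H]2C | intermediate
23 | (1R,2R,3R,5S,6S,7R)-5-allyl-2-hydroxy-1,3-dimethoxy-6-methyl-7-(3,4,5-trimethoxyphenyl)bicyclo[3.2.1]octan-8-one (CNP0275320.1) | C=CC[C@@]12C[C@@H](OC)[C@@H](O)[C@@](OC)(C1=O)[C@@H](c1cc(OC)c(OC)c(OC)c1)[C@@H]2C | target

Total step count: 13. Longest linear sequence: 13 steps (1 → 23).

Steps most likely to fail

Step 5. The allyl bromide may attack the enolate face syn to the C6 methyl group, if the 1,3-related aryl group rather than the adjacent methyl group decides the face. Proton exchange between the hindered enolate and the product may also compete with C-alkylation. The fallback sets out from 1 and rejoins the route at 12; it exchanges the roles of the two allylic groups, so that the group entering last is the one that must end syn to methyl. Alkylation of 1 with allyl bromide 10 (K2CO3, acetone) gives allyl 1-allyl-2-oxocyclopentane-1-carboxylate F1. Its lithium enolate F2 (LDA) is dehydrogenated with N-tert-butylbenzenesulfinimidoyl chloride to allyl 1-allyl-2-oxocyclopent-3-ene-1-carboxylate F3. Rhodium/(S)-BINAP addition of 6 gives allyl (4S)-1-allyl-2-oxo-4-(3,4,5-trimethoxyphenyl)cyclopentane-1-carboxylate F4. Palladium-catalysed decarboxylation–dehydrogenation then gives (4R)-2-allyl-4-(3,4,5-trimethoxyphenyl)cyclopent-2-en-1-one F5. Addition of 9 gives the lithium enolate F6, and alkylation with prenyl bromide 2 should then deliver 12.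

Step 12. Electron transfer may be diverted before the two carbonyl carbons meet: loss of methoxide from the C2 ketyl next to C1, deformylation of the β-keto aldehyde, or reduction at C8. The ketyls may also couple without chelation and give a trans diol. The fallback runs from 20 to 21 and makes no new compound. It gives up outer-sphere electron transfer from samarium(II) and couples the two aldehydes on a low-valent vanadium template, [V2Cl3(THF)6]2[Zn2Cl6] (from VCl3(THF)3 and zinc) in CH2Cl2 at room temperature. This is a known pinacol reagent that engages aldehydes carrying a chelating α-alkoxy group and leaves ketones alone, so the C1 methoxy group serves as the anchor for a chelated cis coupling instead of as a leaving group.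

Step 3. The racemic quaternary centre of 5 may exert substrate control, so that one enantiomer reacts in a mismatched sense and the enantiopurity of the aryl centre is eroded; turnover at the hindered enone may also be slow. The fallback sets out from 6 and rejoins the route at 7; it sets the aryl centre first on the unsubstituted ring. Rhodium/(S)-BINAP addition of 6 to commercial cyclopent-2-en-1-one gives (S)-3-(3,4,5-trimethoxyphenyl)cyclopentan-1-one F7. Equilibrating C-acylation with diallyl carbonate and NaH (THF, reflux) at the α-carbon remote from the aryl group gives allyl (4S)-2-oxo-4-(3,4,5-trimethoxyphenyl)cyclopentane-1-carboxylate F8, the regioisomer being removed by chromatography. Prenylation with 2 (K2CO3, acetone) then gives 7.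

Further compounds
F1 | step 5 | allyl 1-allyl-2-oxocyclopentane-1-carboxylate (racemic) | C=CCOC(=O)C1(CC=C)CCCC1=O
F2 | step 5 | lithium 5-allyl-5-(allyloxycarbonyl)cyclopent-1-en-1-olate (racemic; not isolated) | [Li+].[O-]C1=CCCC1(CC=C)C(=O)OCC=C
F3 | step 5 | allyl 1-allyl-2-oxocyclopent-3-ene-1-carboxylate (racemic) | C=CCOC(=O)C1(CC=C)CC=CC1=O
F4 | step 5 | allyl (4S)-1-allyl-2-oxo-4-(3,4,5-trimethoxyphenyl)cyclopentane-1-carboxylate (both C1 epimers) | C=CCOC(=O)C1(CC=C)C[C@H](c2cc(OC)c(OC)c(OC)c2)CC1=O
F5 | step 5 | (4R)-2-allyl-4-(3,4,5-trimethoxyphenyl)cyclopent-2-en-1-one | O=C1C[C@@H](c2cc(OC)c(OC)c(OC)c2)C=C1CC=C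
F6 | step 5 | lithium (3S,4R)-2-allyl-3-methyl-4-(3,4,5-trimethoxyphenyl)cyclopent-1-en-1-olate (not isolated) | [Li+].[O-]C1=C(CC=C)[C@@H](C)[C@H](c2cc(OC)c(OC)c(OC)c2)C1
F0 | step 12 | none | none
F7 | step 3 | (S)-3-(3,4,5-trimethoxyphenyl)cyclopentan-1-one | O=C1C[C@@H](c2cc(OC)c(OC)c(OC)c2)CC1
F8 | step 3 | allyl (4S)-2-oxo-4-(3,4,5-trimethoxyphenyl)cyclopentane-1-carboxylate (C1 epimers) | C=CCOC(=O)C1C[C@H](c2cc(OC)c(OC)c(OC)c2)CC1=O
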